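**Plan**

- Feature used: the cyclohexene fused to the butenolide carries a quaternary C(CH3)(CH2–) next to the butenolide β-carbon and, next to it, a CH(CH3) with the two methyl groups cis. Its O-bearing CH lies para to the quaternary carbon. A 2-alkoxy-1,3-diene and the cis-methyl pair of (E)-2-methylbut-2-enal give exactly this pattern in a [4+2] addition.
- Cuts, in retrosynthetic order: (a) the C(sp3)–C(sp2) bond between the CH2CH2 arm and the methyl-bearing alkene carbon; (b) the tertiary C–O ether bond; (c) the ring bonds CH2–CH(CH3) and C(quaternary)–C(butenolide β); (d) the butenolide C3–vinyl bond.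
- Forward: the butenolide is bought, a Stille coupling gives the diene, and the [4+2] step closes the carbocycle. The butenolide alkene is then restored and the C7 ketone reduced. The side chain is joined through the ether, and the 12-membered ring is closed last by B-alkyl Suzuki coupling.
- Stereochemistry: C4/C5 come from the chiral Lewis acid and the E geometry of the enal, and C7 from a CBS reduction. The side-chain carbinol comes from an asymmetric methallylboration. The tertiary ether carbon comes from a 1,3-syn iodocarbonate cyclisation followed by inversion in the epoxide opening. The Z alkene comes from trans-hydroalumination/iodination and is retained in the coupling.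

Key step: step 2

Numbering: the bicyclic core is numbered as 2-benzofuran-1(3H)-one (C1 lactone C=O, C3 OCH2, C3a, C4 quaternary, C5 CHMe, C6 CH2, C7 C–O, C7a).

Assumption: the sense of induction in step 2 follows the usual formyl C–H···O, s-trans-enal model, in which the (S)-prolinol-derived oxazaborolidinium ion exposes the Cα-Re face of the enal; should the opposite sense be found, the (R)-catalyst is used and nothing else changes.

**Route**

Step 1
Reactants: 1 3-bromofuran-2(5H)-one; 2 tributyl(1-ethoxyvinyl)stannane
Product: 3 3-(1-ethoxyvinyl)furan-2(5H)-one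
Conditions: PdCl2(PPh3)2 (5 mol%), dioxane, 90 °C; chromatography on Et3N-deactivated silica, used at once
Reagents that add atoms: none
Why: Stille coupling of an α-bromo-butenolide with an α-alkoxyvinylstannane, in which oxidative addition into the activated C(sp2)–Br bond is easy and the neutral conditions keep the enol ether intact.

Step 2
Reactants: 3 3-(1-ethoxyvinyl)furan-2(5H)-one; 4 (E)-2-methylbut-2-enal
Product: 5 (3aS,4S,5R)-7-ethoxy-4,5-dimethyl-1-oxo-1,3,3a,4,5,6-hexahydro-2-benzofuran-4-carbaldehyde
Conditions: (S)-o-tolyl-oxazaborolidinium triflimide [from (S)-α,α-diphenylprolinol, o-tolylboroxine, Tf2NH] (20 mol%), 4 (3 equiv), 4 Å MS, CH2Cl2, −78 → −20 °C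
Reagents that add atoms: none
Why: The cationic boron binds the formyl oxygen of 4 (s-trans enal, formyl C–H···O contact) and lowers its LUMO, so the electron-rich CH2 terminus of the 2-ethoxydiene adds to Cβ and the butenolide β-carbon closes onto Cα in a concerted, strongly asynchronous [4+2] addition (limiting case: Mukaiyama–Michael then Michael). The closest known reaction type is the oxazaborolidinium-catalysed Diels–Alder reaction of 2-oxy-1,3-dienes with α-substituted enals, which gives formyl-bearing quaternary carbons. The six-membered carbocycle is closed by intermolecular suprafacial–suprafacial cycloaddition, both ring bonds forming in the same step. C4 and C5 are set together: the cis methyl pair is copied from the E geometry of 4, and the absolute configuration (4S,5R) comes from the catalyst, whose aryl group should shield the Cα-Si face so that the diene adds to the Cα-Re face; C3a follows the endo/exo preference and is of no consequence because it becomes sp2 in step 5. The step needs regioselectivity (ethoxy carbon para to the quaternary carbon), which the ethoxy donor and the acceptor character of the butenolide β-carbon secure together, and facial selectivity, which the catalyst secures. It also needs C=C over C=O selectivity in 4, expected because O-closure onto the oxocarbenium ion is reversible under the Lewis acid whereas C–C closure is not.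

Step 3
Reactants: 5 (3aS,4S,5R)-7-ethoxy-4,5-dimethyl-1-oxo-1,3,3a,4,5,6-hexahydro-2-benzofuran-4-carbaldehyde
Product: 6 (3aS,4S,5R)-4-ethenyl-7-ethoxy-4,5-dimethyl-3a,4,5,6-tetrahydro-2-benzofuran-1(3H)-one
Conditions: Ph3PCH3Br, KHMDS, THF, −78 → 0 °C
Reagents that add atoms: methyltriphenylphosphonium bromide, C[P+](c1ccccc1)(c1ccccc1)c1ccccc1.[Br-]
Why: Wittig methylenation, in which the non-enolisable neopentyl aldehyde is far more electrophilic than the vinylogous-carbonate lactone and no stereocentre is touched.

Step 4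
Reactants: 6 (3aS,4S,5R)-4-ethenyl-7-ethoxy-4,5-dimethyl-3a,4,5,6-tetrahydro-2-benzofuran-1(3H)-one
Product: 7 (3aR,4S,5R)-4-ethenyl-4,5-dimethyl-3a,4,5,6-tetrahydro-2-benzofuran-1,7(3H,7aH)-dione (C7a epimers and enol form)
Conditions: 1 M HCl, THF, rt
Reagents that add atoms: water, O
Why: Acid-catalysed enol ether hydrolysis (C-protonation at C7a, capture of the oxocarbenium ion by water, loss of ethanol), to which the monosubstituted alkene and the lactone are inert; the uncontrolled C7a centre is removed in step 5.

Step 5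
Reactants: 7 (3aR,4S,5R)-4-ethenyl-4,5-dimethyl-3a,4,5,6-tetrahydro-2-benzofuran-1,7(3H,7aH)-dione
Product: 10 (4S,5R)-4-ethenyl-4,5-dimethyl-5,6-dihydro-2-benzofuran-1,7(3H,4H)-dione, via 7a-phenylselanyl keto lactone 8 (not isolated), via selenoxide 9 (not isolated)
Conditions: PhSeCl, pyridine, CH2Cl2, 0 °C; then 30% H2O2 (2 equiv), 0 °C → rt
Reagents that add atoms: none
Why: α-Selenenylation of a β-dicarbonyl compound followed by selenoxide syn-elimination; the PhSeCl–pyridine complex should take the enol of the β-keto lactone in preference to the isolated alkene, selenium enters cis to the C3a hydrogen (cis-fused bicycle), and that hydrogen is the only one available, so the alkene can form only between C3a and C7a.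

Step 6
Reactants: 10 (4S,5R)-4-ethenyl-4,5-dimethyl-5,6-dihydro-2-benzofuran-1,7(3H,4H)-dione
Product: 11 (4S,5R,7R)-4-ethenyl-7-hydroxy-4,5-dimethyl-4,5,6,7-tetrahydro-2-benzofuran-1(3H)-one
Conditions: (S)-Me-CBS (0.5 equiv), catecholborane (1.5 equiv), toluene, −78 °C; MeOH quench
Reagents that add atoms: none
Why: CBS reduction, in which the ketone binds boron anti to its larger sp2 (C7a) side and hydride is delivered to the C7 Si face (the face of the two methyl groups), so the hydroxyl ends up cis to the vinyl group (7R) by reagent control; catecholborane at low temperature reduces the conjugated ketone 1,2 and leaves lactone and alkene alone.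

Step 7
Reactants: 12 but-2-yn-1-ol
Product: 14 (2Z)-3-iodobut-2-en-1-ol, via cyclic alkenylalanate 13 (not isolated)
Conditions: Red-Al (1.5 equiv), THF, 0 °C → rt; then I2, −78 → 0 °C
Reagents that add atoms: iodine, II
Why: Hydroxyl-directed trans-hydroalumination of a propargylic alcohol places aluminium on C3 in a five-membered ring, and iodinolysis with retention gives the iodide cis to CH2OH (Z).

Step 8
Reactants: 14 (2Z)-3-iodobut-2-en-1-ol
Product: 15 (2Z)-3-iodobut-2-enal
Conditions: MnO2 (excess), CH2Cl2, rt, dark; used at once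
Reagents that add atoms: none
Why: Allylic oxidation with MnO2 under neutral conditions, which should avoid Z → E isomerisation of the enal.

Step 9
Reactants: 15 (2Z)-3-iodobut-2-enal; 16 2-methylallylmagnesium chloride
Product: 19 (2Z,4S)-2-iodo-6-methylhepta-2,6-dien-4-ol, via B-methallyldiisopinocampheylborane 17 (not isolated), via borinate ester 18 (not isolated)
Conditions: (−)-Ipc2BOMe [from (+)-α-pinene], 16, Et2O, −78 °C → rt; then 15, −78 °C; then 3 M NaOH, 30% H2O2, 0 °C → rt
Reagents that add atoms: none
Why: Brown asymmetric methallylboration through a chair transition state, in which the reagent of the (+)-α-pinene series attacks the aldehyde Si face and sets the carbinol as 4S.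

Step 10
Reactants: 19 (2Z,4S)-2-iodo-6-methylhepta-2,6-dien-4-ol
Product: 20 tert-butyl (2Z,4S)-2-iodo-6-methylhepta-2,6-dien-4-yl carbonate
Conditions: Boc2O, DMAP (cat.), MeCN, rt
Reagents that add atoms: di-tert-butyl dicarbonate, CC(C)(C)OC(=O)OC(=O)OC(C)(C)C
Why: DMAP-catalysed acylation of a secondary alcohol to the mixed carbonate, with no change at the stereocentre.

Step 11
Reactants: 20 tert-butyl (2Z,4S)-2-iodo-6-methylhepta-2,6-dien-4-yl carbonate
Product: 21 (4R,6S)-4-(iodomethyl)-6-[(1Z)-2-iodoprop-1-en-1-yl]-4-methyl-1,3-dioxan-2-one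
Conditions: IBr (1.2 equiv), toluene, −85 °C; aq. Na2S2O3/NaHCO3
Reagents that add atoms: iodine monobromide, IBr
Why: Iodocarbonate cyclisation, in which the carbonyl oxygen closes onto the iodonium ion of the electron-rich 1,1-disubstituted alkene (the deactivated vinyl iodide is left alone) through a chair with the alkenyl group and CH2I both equatorial, setting the tertiary C–O centre 1,3-syn (4R) with loss of the tert-butyl group.

Step 12
Reactants: 21 (4R,6S)-4-(iodomethyl)-6-[(1Z)-2-iodoprop-1-en-1-yl]-4-methyl-1,3-dioxan-2-one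
Product: 22 (2S,3Z)-4-iodo-1-[(2R)-2-methyloxiran-2-yl]pent-3-en-2-ol
Conditions: K2CO3 (3 equiv), MeOH, rt
Reagents that add atoms: none
Why: Carbonate methanolysis followed by intramolecular Williamson closure of the tertiary alkoxide onto CH2I, so the tertiary C–O bond is never broken and its configuration is retained.

Step 13
Reactants: 22 (2S,3Z)-4-iodo-1-[(2R)-2-methyloxiran-2-yl]pent-3-en-2-ol
Product: 23 tert-butyl{[(2S,3Z)-4-iodo-1-[(2R)-2-methyloxiran-2-yl]pent-3-en-2-yl]oxy}dimethylsilane
Conditions: TBSCl, imidazole, DMF, rt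
Reagents that add atoms: tert-butyldimethylsilyl chloride, CC(C)(C)[Si](C)(C)Cl
Why: Silylation of the secondary alcohol, which removes the internal nucleophile before the Lewis-acid step and does not participate in epoxide opening.

Step 14
Reactants: 11 (4S,5R,7R)-4-ethenyl-7-hydroxy-4,5-dimethyl-4,5,6,7-tetrahydro-2-benzofuran-1(3H)-one; 23 tert-butyl{[(2S,3Z)-4-iodo-1-[(2R)-2-methyloxiran-2-yl]pent-3-en-2-yl]oxy}dimethylsilane
Product: 24 (4S,5R,7R)-7-{[(2S,4S,5Z)-4-{[tert-butyl(dimethyl)silyl]oxy}-1-hydroxy-6-iodo-2-methylhept-5-en-2-yl]oxy}-4-ethenyl-4,5-dimethyl-4,5,6,7-tetrahydro-2-benzofuran-1(3H)-one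
Conditions: BF3·OEt2 (10 mol%), CH2Cl2 (concentrated), −40 °C, slow addition of 23 to 11 (1.5 equiv, excess recovered)
Reagents that add atoms: none
Why: Lewis-acid-catalysed alcoholysis of a 2,2-disubstituted epoxide, which takes place at the tertiary carbon in a borderline SN2 process with inversion (2R epoxide → 2S ether) and leaves the primary hydroxyl; keeping the alcohol in excess over the activated epoxide should hold back hydride-shift rearrangement and attack by the product's own primary hydroxyl.

Step 15
Reactants: 24 (4S,5R,7R)-7-{[(2S,4S,5Z)-4-{[tert-butyl(dimethyl)silyl]oxy}-1-hydroxy-6-iodo-2-methylhept-5-en-2-yl]oxy}-4-ethenyl-4,5-dimethyl-4,5,6,7-tetrahydro-2-benzofuran-1(3H)-one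
Product: 26 tert-butyldimethylsilyl ether of the target (silyl group on the allylic secondary oxygen), via B-alkyl-9-BBN borane 25 (not isolated)
Conditions: 9-BBN (3 equiv), THF, rt; then H2O; slow addition to PdCl2(dppf) (20 mol%), AsPh3 (40 mol%), Cs2CO3 (3 equiv), DMF/THF/H2O, rt, 2 mM
Reagents that add atoms: none
Why: Anti-Markovnikov hydroboration of the only monosubstituted alkene followed by intramolecular B-alkyl Suzuki–Miyaura coupling at high dilution, which closes the 12-membered ring with retention of the vinyl iodide geometry (Z); the free primary hydroxyl is carried as its borinate and released on work-up.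

Step 16
Reactants: 26 tert-butyldimethylsilyl ether of the target
Product: 27 target
Conditions: HF·pyridine, pyridine, THF, 0 °C → rt
Reagents that add atoms: none
Why: Fluoride-mediated cleavage of the secondary silyl ether under buffered, non-basic conditions that should leave the butenolide, the tertiary ether and the allylic alcohol untouched.

**Compound list**

1 | 3-bromofuran-2(5H)-one | BrC1=CCOC1=O | starting material
2 | tributyl(1-ethoxyvinyl)stannane | CCCC[Sn](CCCC)(CCCC)C(=C)OCC | starting material
3 | 3-(1-ethoxyvinyl)furan-2(5H)-one | C=C(OCC)C1=CCOC1=O | intermediate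
4 | (E)-2-methylbut-2-enal | C/C=C(\C)C=O | starting material
5 | (3aS,4S,5R)-7-ethoxy-4,5-dimethyl-1-oxo-1,3,3a,4,5,6-hexahydro-2-benzofuran-4-carbaldehyde (endo adduct; 4-Me cis to 5-Me) | CCOC1=C2C(=O)OC[C@H]2[C@@](C)(C=O)[C@H](C)C1 | intermediate
6 | (3aS,4S,5R)-4-ethenyl-7-ethoxy-4,5-dimethyl-3a,4,5,6-tetrahydro-2-benzofuran-1(3H)-one | CCOC1=C2C(=O)OC[C@H]2[C@@](C)(C=C)[C@H](C)C1 | intermediate
7 | (3aR,4S,5R)-4-ethenyl-4,5-dimethyl-3a,4,5,6-tetrahydro-2-benzofuran-1,7(3H,7aH)-dione (C7a not defined; keto/enol mixture) | O=C1C2C(=O)OC[C@H]2[C@@](C)(C=C)[C@H](C)C1 | intermediate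
8 | 7a-(phenylselanyl) derivative of 7, selenium cis to the C3a hydrogen (formed in the flask) | O=C1[C@@]2([Se]c3ccccc3)C(=O)OC[C@H]2[C@@](C)(C=C)[C@H](C)C1 | intermediate
9 | selenoxide of 8 (formed in the flask) | O=C1[C@@]2([Se](=O)c3ccccc3)C(=O)OC[C@H]2[C@@](C)(C=C)[C@H](C)C1 | intermediate
10 | (4S,5R)-4-ethenyl-4,5-dimethyl-5,6-dihydro-2-benzofuran-1,7(3H,4H)-dione | O=C2C[C@@H](C)[C@](C)(C=C)C1=C2C(=O)OC1 | intermediate
11 | (4S,5R,7R)-4-ethenyl-7-hydroxy-4,5-dimethyl-4,5,6,7-tetrahydro-2-benzofuran-1(3H)-one | O[C@@H]2C[C@@H](C)[C@](C)(C=C)C1=C2C(=O)OC1 | intermediate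
12 | but-2-yn-1-ol | CC#CCO | starting material
13 | sodium cyclic alkenylalanate from 12 and Red-Al (formed in the flask) | CC1=CCO[Al-]1(OCCOC)OCCOC.[Na+] | intermediate
14 | (2Z)-3-iodobut-2-en-1-ol | C/C(I)=C/CO | intermediate
15 | (2Z)-3-iodobut-2-enal | C/C(I)=C/C=O | intermediate
16 | 2-methylallylmagnesium chloride | C=C(C)C[Mg]Cl | starting material
17 | B-(2-methylallyl)diisopinocampheylborane, (+)-α-pinene series (formed in the flask) | C=C(C)CB([C@@H]1C[C@@H]2C[C@H]([C@H]1C)C2(C)C)[C@@H]1C[C@@H]2C[C@H]([C@H]1C)C2(C)C | intermediate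
18 | diisopinocampheylborinate ester of 19 (formed in the flask) | C/C(I)=C/[C@H](CC(C)=C)OB([C@@H]1C[C@@H]2C[C@H]([C@H]1C)C2(C)C)[C@@H]1C[C@@H]2C[C@H]([C@H]1C)C2(C)C | intermediate
19 | (2Z,4S)-2-iodo-6-methylhepta-2,6-dien-4-ol | C/C(I)=C/[C@@H](O)CC(C)=C | intermediate
20 | tert-butyl (2Z,4S)-2-iodo-6-methylhepta-2,6-dien-4-yl carbonate | C/C(I)=C/[C@@H](OC(=O)OC(C)(C)C)CC(C)=C | intermediate
21 | (4R,6S)-4-(iodomethyl)-6-[(1Z)-2-iodoprop-1-en-1-yl]-4-methyl-1,3-dioxan-2-one | C/C(I)=C/[C@@H]1C[C@](C)(CI)OC(=O)O1 | intermediate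
22 | (2S,3Z)-4-iodo-1-[(2R)-2-methyloxiran-2-yl]pent-3-en-2-ol | C/C(I)=C/[C@@H](O)C[C@]1(C)CO1 | intermediate
23 | tert-butyl{[(2S,3Z)-4-iodo-1-[(2R)-2-methyloxiran-2-yl]pent-3-en-2-yl]oxy}dimethylsilane | C/C(I)=C/[C@@H](O[Si](C)(C)C(C)(C)C)C[C@]1(C)CO1 | intermediate
24 | (4S,5R,7R)-7-{[(2S,4S,5Z)-4-(TBS-oxy)-1-hydroxy-6-iodo-2-methylhept-5-en-2-yl]oxy}-4-ethenyl-4,5-dimethyl-4,5,6,7-tetrahydro-2-benzofuran-1(3H)-one | C/C(I)=C/[C@@H](O[Si](C)(C)C(C)(C)C)C[C@@](C)(CO)O[C@@H]2C[C@@H](C)[C@](C)(C=C)C1=C2C(=O)OC1 | intermediate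
25 | 9-BBN adduct of 24: B-alkyl borane on the former vinyl terminus, primary hydroxyl as 9-BBN borinate (formed in the flask) | C/C(I)=C/[C@@H](O[Si](C)(C)C(C)(C)C)C[C@@](C)(COB3C4CCCC3CCC4)O[C@@H]2C[C@@H](C)[C@](C)(CCB3C4CCCC3CCC4)C1=C2C(=O)OC1 | intermediate
26 | tert-butyldimethylsilyl ether of the target (silyl on the allylic secondary oxygen) | C/C1=C/[C@@H](O[Si](C)(C)C(C)(C)C)C[C@@](C)(CO)O[C@@H]2C[C@@H](C)[C@](C)(CC1)C1=C2C(=O)OC1 | intermediate
27 | target | C/C1=C/[C@@H](O)C[C@@](C)(CO)O[C@@H]2C[C@@H](C)[C@](C)(CC1)C1=C2C(=O)OC1 | target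

**Step count and risks**

Total: 16 steps (core, steps 1–6; side chain, steps 7–13; union and endgame, steps 14–16). Longest linear sequence: 10 steps (steps 7–16, from but-2-yn-1-ol).

Steps most likely to fail:

1. Step 2. The cross-conjugated lactone lowers the diene HOMO and its carbonyl can hold on to the cationic boron catalyst, so turnover may stall and facial selectivity may erode. Adventitious acid may also cleave the enol ether, and reversible O-closure (hetero-Diels–Alder) may divert material. Fallback: asymmetric catalysis is replaced by resolution. Starting from 3 and 4, the cycloaddition is run with a stoichiometric achiral Lewis acid (Me2AlCl, CH2Cl2, −78 °C) or at 12–15 kbar without promoter. This should give the racemic adduct, that is 5 together with its mirror image, the ent-adduct F1. Preparative chromatography on a chiral stationary phase removes F1, and the route is rejoined at 5.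

2. Step 14. The Lewis-acid-activated epoxide may undergo a 1,2-hydride shift to the aldehyde, or be opened by the primary hydroxyl of the product, faster than it is captured by the hindered secondary alcohol. Partial ionisation at the tertiary carbon would also erode the inversion. Fallback: the order of the two unions is reversed, so that the C–O bond is formed inside the ring. Starting from 11, hydroboration with 9-BBN gives the O-borylated B-alkyl-9-BBN adduct F2. This is cross-coupled with 23 (PdCl2(dppf), AsPh3, Cs2CO3, DMF/THF/H2O) to the seco epoxy alcohol F3. Ring-closing epoxide opening at the tertiary carbon with inversion (BF3·OEt2 or Sc(OTf)3, CH2Cl2, high dilution) then gives 26, where the route is rejoined.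

3. Step 6. The intrinsic bias of the ring (hydride delivery anti to the C5 methyl group) may override the catalyst and give the C7 epimer, and conjugate reduction of the doubly activated alkene may compete. Fallback: substrate control followed by inversion. Starting from 10, Luche reduction (NaBH4, CeCl3·7H2O, MeOH, −78 °C) should give the C7-epimeric alcohol F4. A Mitsunobu reaction with 4-nitrobenzoic acid (PPh3, DIAD, THF) inverts C7 to the 4-nitrobenzoate F5, and methanolysis (K2CO3, MeOH, 0 °C) returns 11.

**Further compounds**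

F1 | step 2 | (3aR,4R,5S)-7-ethoxy-4,5-dimethyl-1-oxo-1,3,3a,4,5,6-hexahydro-2-benzofuran-4-carbaldehyde (enantiomer of 5) | CCOC1=C2C(=O)OC[C@@H]2[C@](C)(C=O)[C@@H](C)C1
F2 | step 14 | 9-BBN adduct of 11 (B-alkyl borane on the former vinyl terminus, C7 hydroxyl as 9-BBN borinate) | O(B3C4CCCC3CCC4)[C@@H]2C[C@@H](C)[C@](C)(CCB3C4CCCC3CCC4)C1=C2C(=O)OC1
F3 | step 14 | (4S,5R,7R)-7-hydroxy-4,5-dimethyl-4-[(3Z,5S)-5-(TBS-oxy)-3-methyl-6-[(2R)-2-methyloxiran-2-yl]hex-3-en-1-yl]-4,5,6,7-tetrahydro-2-benzofuran-1(3H)-one | O[C@@H]2C[C@@H](C)[C@](C)(CC/C(C)=C\[C@@H](O[Si](C)(C)C(C)(C)C)C[C@]3(C)CO3)C1=C2C(=O)OC1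
F4 | step 6 | (4S,5R,7S)-4-ethenyl-7-hydroxy-4,5-dimethyl-4,5,6,7-tetrahydro-2-benzofuran-1(3H)-one | O[C@H]2C[C@@H](C)[C@](C)(C=C)C1=C2C(=O)OC1
F5 | step 6 | (4S,5R,7R)-4-ethenyl-4,5-dimethyl-1-oxo-1,3,4,5,6,7-hexahydro-2-benzofuran-7-yl 4-nitrobenzoate | O=C(O[C@@H]2C[C@@H](C)[C@](C)(C=C)C1=C2C(=O)OC1)c1ccc(cc1)[N+](=O)[O-]
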